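**Retrosynthetic overview**

1. Target 22 ⇐ ring B acyloin from the C8=C9 alkene of spirodiene 19 (dihydroxylation, then oxidation). The ring A bromohydrin and exocyclic methylene ⇐ spiro vinylogous ester 10 (methyl addition with carbonyl transposition, α′-bromination, deconjugation, hydride reduction).
2. Key disconnection: ring B (bonds C6–C7 and C10–C11) by a catalytic enantioselective Diels–Alder reaction of the achiral exocyclic enone 6 (C6=C11) with 2-(chloromethyl)buta-1,3-diene 9 (C7–C10), which also delivers the CH2Cl group.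
3. Enabling feature: the spiro carbon C6 of ring B is α to ring A carbon C1, whose exocyclic methylene is a carbonyl at another oxidation level, so C6=C11 can be an α-methylene ketone dienophile. Ring B atoms C7–C8–C9–C10 (CH2–C(=O)–C(OH)(CH2Cl)–CH2) are a 2-substituted butadiene at the alkene oxidation level. The C1/C3 oxygenation plus C5 gem-dimethyl of ring A is dimedone, so the dienophile has no stereocentre.
4. Ring order: ring A is bought (dimedone); ring B is the last ring closed (step 5). All other stereocentres are relayed from the spiro centre.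

Key step: step 5

**Remarks and assumptions**

- Assumption: 2-methyl-2-vinyloxirane (7) is taken as commercially available.
- Assumption: the sense of induction of the chiral acid in step 5 is selectable through the catalyst enantiomer.
- Numbering: all spiro compounds are named with one fixed numbering, not always the lowest-locant one. Ring A = C1–C5 (C1 carries the exocyclic methylene in the target, C3 = carbinol, C4 = C–Br, C5 = CMe2), C6 = spiro carbon, ring B = C7–C11 (C7 = CH2 next to C8, C9 bears CH2Cl).
- Descriptors: changes of the C6 descriptor (S in 10–12, R from 13 on) reflect CIP priorities only; the centre is never inverted.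

**Route**

Step 1
Reactants: 1 dimedone (5,5-dimethylcyclohexane-1,3-dione)
Product: 2 5,5-dimethyl-3-(2-methylpropoxy)cyclohex-2-en-1-one
Conditions: iBuOH, TsOH (cat.), toluene, reflux, Dean–Stark
Reagents that add atoms: 2-methylpropan-1-ol, CC(C)CO
Why: Acid-catalysed condensation of the enolised 1,3-diketone with the alcohol (vinylogous ester formation), driven by azeotropic removal of water; no stereocentre is formed.

Step 2
Reactants: 2 5,5-dimethyl-3-(2-methylpropoxy)cyclohex-2-en-1-one
Product: 6 5,5-dimethyl-6-methylidene-3-(2-methylpropoxy)cyclohex-2-en-1-one, via lithium enolate 3 (not isolated), via Mannich base 4 (not isolated), via trimethylammonium iodide 5 (not isolated)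
Conditions: LiN(iPr)2, THF, −78 °C; CH2=NMe2+ I−, −78 °C → rt; MeI, rt; aq. NaHCO3, CH2Cl2, rt; product used directly
Reagents that add atoms: N,N-dimethylmethylideneammonium iodide (Eschenmoser's salt), C=[N+](C)C.[I-]
Why: Kinetic deprotonation of a vinylogous ester occurs at the α′ carbon C6, the enolate is aminomethylated (Mannich reaction), and quaternisation followed by E1cB elimination gives the exocyclic enone, which cannot tautomerise because C5 is quaternary; no stereocentre remains.

Step 3
Reactants: 7 2-methyl-2-vinyloxirane (racemic)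
Product: 8 2-methylidenebut-3-en-1-ol
Conditions: LiN(iPr)2, Et2O, 0 °C → rt; H2O
Reagents that add atoms: none
Why: Lithium amide-promoted isomerisation of an epoxide to an allylic alcohol (syn β-elimination), in which only the methyl hydrogens can be removed; the stereocentre of 7 is lost, so the racemate serves.

Step 4
Reactants: 8 2-methylidenebut-3-en-1-ol
Product: 9 2-(chloromethyl)buta-1,3-diene
Conditions: PPh3, CCl4, CH2Cl2, 0 °C → rt; handled as a solution
Reagents that add atoms: tetrachloromethane, ClC(Cl)(Cl)Cl
Why: Appel chlorination of a primary allylic alcohol (chloride displaces the alkoxyphosphonium group, and the SN2′ path is degenerate for this allyl unit); no stereocentre is formed.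

Step 5
Reactants: 6 5,5-dimethyl-6-methylidene-3-(2-methylpropoxy)cyclohex-2-en-1-one; 9 2-(chloromethyl)buta-1,3-diene
Product: 10 (6S)-9-(chloromethyl)-5,5-dimethyl-3-(2-methylpropoxy)spiro[5.5]undeca-2,8-dien-1-one
Conditions: chiral imidodiphosphorimidate (IDPi) Brønsted acid (5 mol %), 9 (3 equiv), CH2Cl2, −40 °C
Reagents that add atoms: none
Why: The strongly acidic, confined chiral Brønsted acid activates the carbonyl oxygen of the s-cis-locked exocyclic enone of 6, and diene 9 adds in a concerted, asynchronous [4+2] cycloaddition in which the C10–C11 bond (diene terminus to the exocyclic CH2) runs ahead of the C6–C7 bond. The closest known reaction type is the chiral-acid-catalysed spirocyclising Diels–Alder reaction of α-methylene cycloalkanones with isoprene-type 2-substituted butadienes, which gives spiro[5.5]undecenones. Ring B is closed in the [4+2] cycloaddition mode, both of its new σ bonds (C6–C7 and C10–C11) being made in this one step. The only new stereocentre, the quaternary spiro carbon C6, is controlled by the catalyst, whose chiral anion pocket differentiates the enantiotopic faces of the achiral dienophile; the catalyst enantiomer that leads to (6S)-10 is chosen. The step needs para regioselectivity (C9 with its CH2Cl group placed 1,4 to C6), which is secured because the larger HOMO coefficient of a 2-substituted diene lies on the terminus next to the substituted carbon and pairs with the electrophilic exocyclic CH2. It also needs site selectivity for the exocyclic C=C, secured because the endocyclic C=C of 6 is a donor-substituted enol ether and the C5 gem-dimethyl group prevents isomerisation of the exocyclic enone.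

Step 6
Reactants: 10 (6S)-9-(chloromethyl)-5,5-dimethyl-3-(2-methylpropoxy)spiro[5.5]undeca-2,8-dien-1-one
Product: 12 (6S)-9-(chloromethyl)-1,5,5-trimethylspiro[5.5]undeca-1,8-dien-3-one, via tertiary carbinol 11 (not isolated)
Conditions: MeLi, CeCl3, THF, −78 → 0 °C; then 1 M HCl, THF, rt
Reagents that add atoms: methyllithium, [Li]C
Why: Stork–Danheiser sequence, in which the organocerium reagent adds 1,2 to the hindered, enolisable vinylogous ester carbonyl and aqueous acid hydrolyses the enol ether and dehydrates the β-hydroxy ketone (1,3-carbonyl transposition); the C1 stereocentre of 11 is destroyed and the spiro centre is untouched.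

Step 7
Reactants: 12 (6S)-9-(chloromethyl)-1,5,5-trimethylspiro[5.5]undeca-1,8-dien-3-one
Product: 15 (4R,6R)-4-bromo-9-(chloromethyl)-1,5,5-trimethylspiro[5.5]undeca-1,8-dien-3-one, via lithium dienolate 13 (not isolated), via silyl enol ether 14 (not isolated)
Conditions: LiN(iPr)2, THF, −78 °C; Me3SiCl, −78 → 0 °C; NBS, THF, −78 °C; Et3N (cat.), CH2Cl2, rt if equilibration at C4 is needed
Reagents that add atoms: N-bromosuccinimide, O=C1CCC(=O)N1Br
Why: α′-Bromination of an enone through its cross-conjugated silyl enol ether, in which the amide base removes a C4 proton kinetically and NBS brominates the 2-silyloxydiene 14 at its terminal carbon C4; the new C4 stereocentre is expected to arise by approach of NBS anti to the ring B methylene (C11) that is pseudoaxial on ring A, and the same epimer (Br equatorial, cis to C7) should also be the thermodynamically preferred one that enolisation would restore.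

Step 8
Reactants: 15 (4R,6R)-4-bromo-9-(chloromethyl)-1,5,5-trimethylspiro[5.5]undeca-1,8-dien-3-one
Product: 17 (4R,6R)-4-bromo-9-(chloromethyl)-5,5-dimethyl-1-methylidenespiro[5.5]undec-8-en-3-one, via silyl dienol ether 16 (not isolated)
Conditions: Me3SiOTf, Et3N, CH2Cl2, 0 °C; then Bu4NF, AcOH, THF, −78 °C; crude product taken on at once
Reagents that add atoms: none
Why: Deconjugation by kinetic protonation of a dienolate, in which soft enolisation removes a proton from the accessible C1 methyl group rather than the hindered tertiary C4–H to give the linear silyl dienol ether 16, and buffered fluoride releases the dienolate, which is protonated at the α-carbon C2 faster than at the γ-carbon; no stereocentre is formed and C4 is not involved.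

Step 9
Reactants: 17 (4R,6R)-4-bromo-9-(chloromethyl)-5,5-dimethyl-1-methylidenespiro[5.5]undec-8-en-3-one
Product: 18 (3S,4R,6R)-4-bromo-9-(chloromethyl)-5,5-dimethyl-1-methylidenespiro[5.5]undec-8-en-3-ol
Conditions: iBu2AlH, THF, −78 °C
Reagents that add atoms: none
Why: 1,2-Reduction of the ketone with a bulky aluminium hydride at low temperature, before the β,γ-enone can reconjugate; the axial C5 methyl group blocks the axial trajectory at C3, so hydride is delivered equatorially and the new C3 hydroxyl is axial and cis to the equatorial bromine.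

Step 10
Reactants: 18 (3S,4R,6R)-4-bromo-9-(chloromethyl)-5,5-dimethyl-1-methylidenespiro[5.5]undec-8-en-3-ol
Product: 19 (3S,4R,6R)-4-bromo-9-(chloromethyl)-5,5-dimethyl-1-methylidene-3-(triethylsilyloxy)spiro[5.5]undec-8-ene
Conditions: Et3SiOTf, 2,6-lutidine, CH2Cl2, −78 → 0 °C
Reagents that add atoms: triethylsilyl trifluoromethanesulfonate, CC[Si](CC)(CC)OS(=O)(=O)C(F)(F)F
Why: Silylation of the hindered secondary alcohol with a silyl triflate and a non-nucleophilic base, which keeps the ring A carbinol out of the later oxidation; no stereocentre is affected.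

Step 11
Reactants: 19 (3S,4R,6R)-4-bromo-9-(chloromethyl)-5,5-dimethyl-1-methylidene-3-(triethylsilyloxy)spiro[5.5]undec-8-ene
Product: 20 (3S,4R,6R,8R,9S)-4-bromo-9-(chloromethyl)-5,5-dimethyl-1-methylidene-3-(triethylsilyloxy)spiro[5.5]undecane-8,9-diol
Conditions: OsO4 (2 mol %), NMO, acetone/H2O (4:1), 0 °C → rt
Reagents that add atoms: 4-methylmorpholine N-oxide, C[N+]1([O-])CCOCC1; water, O (both oxygen atoms are passed on through catalytic OsO4, O=[Os](=O)(=O)=O)
Why: Upjohn dihydroxylation (syn addition), in which the trisubstituted ring B alkene is expected to react before the exocyclic methylene, which sits next to the quaternary C6 and is shielded on one face by the axial silyloxy and methyl groups and on the other by the axial ring B methylene; osmylation anti to the C1 arm that is axial on ring B sets C9 (hydroxyl cis to the C5 arm) and the temporary C8 centre.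

Step 12
Reactants: 20 (3S,4R,6R,8R,9S)-4-bromo-9-(chloromethyl)-5,5-dimethyl-1-methylidene-3-(triethylsilyloxy)spiro[5.5]undecane-8,9-diol
Product: 21 (3S,4R,6R,9S)-4-bromo-9-(chloromethyl)-9-hydroxy-5,5-dimethyl-1-methylidene-3-(triethylsilyloxy)spiro[5.5]undecan-8-one
Conditions: IBX, DMSO, rt
Reagents that add atoms: none
Why: IBX oxidation of the secondary hydroxyl of a secondary/tertiary vicinal diol to the α-hydroxy ketone without glycol cleavage; the tertiary C9 carbinol cannot be oxidised and keeps its configuration, and the C8 stereocentre is removed.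

Step 13
Reactants: 21 (3S,4R,6R,9S)-4-bromo-9-(chloromethyl)-9-hydroxy-5,5-dimethyl-1-methylidene-3-(triethylsilyloxy)spiro[5.5]undecan-8-one
Product: 22 (3S,4R,6R,9S)-4-bromo-9-(chloromethyl)-3,9-dihydroxy-5,5-dimethyl-1-methylidenespiro[5.5]undecan-8-one (target)
Conditions: HF·pyridine, THF, 0 °C
Reagents that add atoms: none
Why: Fluoride-mediated cleavage of the triethylsilyl ether under non-basic conditions, which leave the α-ketol, the chlorohydrin (no alkoxide, hence no epoxide formation) and the exocyclic alkene untouched; no stereocentre is affected.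

**Compound list**

1 | dimedone (5,5-dimethylcyclohexane-1,3-dione) | CC1(C)CC(=O)CC(=O)C1 | starting material
2 | 5,5-dimethyl-3-(2-methylpropoxy)cyclohex-2-en-1-one | CC(C)COC1=CC(=O)CC(C)(C)C1 | intermediate
3 | lithium 3,3-dimethyl-5-(2-methylpropoxy)cyclohexa-1,5-dien-1-olate | [Li]OC1=CC(C)(C)CC(OCC(C)C)=C1 | intermediate
4 | 6-[(dimethylamino)methyl]-5,5-dimethyl-3-(2-methylpropoxy)cyclohex-2-en-1-one (racemic) | CN(C)CC1C(=O)C=C(OCC(C)C)CC1(C)C | intermediate
5 | {[6,6-dimethyl-4-(2-methylpropoxy)-2-oxocyclohex-3-en-1-yl]methyl}trimethylammonium iodide (racemic) | C[N+](C)(C)CC1C(=O)C=C(OCC(C)C)CC1(C)C.[I-] | intermediate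
6 | 5,5-dimethyl-6-methylidene-3-(2-methylpropoxy)cyclohex-2-en-1-one | C=C1C(=O)C=C(OCC(C)C)CC1(C)C | intermediate
7 | 2-methyl-2-vinyloxirane (racemic) | CC1(CO1)C=C | starting material
8 | 2-methylidenebut-3-en-1-ol | C=CC(=C)CO | intermediate
9 | 2-(chloromethyl)buta-1,3-diene | C=CC(=C)CCl | intermediate
10 | (6S)-9-(chloromethyl)-5,5-dimethyl-3-(2-methylpropoxy)spiro[5.5]undeca-2,8-dien-1-one | O=C1C=C(OCC(C)C)CC(C)(C)[C@@]12CCC(CCl)=CC2 | intermediate
11 | (1RS,6S)-9-(chloromethyl)-1,5,5-trimethyl-3-(2-methylpropoxy)spiro[5.5]undeca-2,8-dien-1-ol | CC1(O)C=C(OCC(C)C)CC(C)(C)[C@@]12CCC(CCl)=CC2 | intermediate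
12 | (6S)-9-(chloromethyl)-1,5,5-trimethylspiro[5.5]undeca-1,8-dien-3-one | CC1=CC(=O)CC(C)(C)[C@@]12CCC(CCl)=CC2 | intermediate
13 | lithium (6R)-9-(chloromethyl)-1,5,5-trimethylspiro[5.5]undeca-1,3,8-trien-3-olate | CC1=CC(O[Li])=CC(C)(C)[C@@]12CCC(CCl)=CC2 | intermediate
14 | (6R)-9-(chloromethyl)-1,5,5-trimethyl-3-(trimethylsilyloxy)spiro[5.5]undeca-1,3,8-triene | CC1=CC(O[Si](C)(C)C)=CC(C)(C)[C@@]12CCC(CCl)=CC2 | intermediate
15 | (4R,6R)-4-bromo-9-(chloromethyl)-1,5,5-trimethylspiro[5.5]undeca-1,8-dien-3-one | CC1=CC(=O)[C@H](Br)C(C)(C)[C@@]12CCC(CCl)=CC2 | intermediate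
16 | (4R,6R)-4-bromo-9-(chloromethyl)-5,5-dimethyl-1-methylidene-3-(trimethylsilyloxy)spiro[5.5]undeca-2,8-diene | C=C1C=C(O[Si](C)(C)C)[C@H](Br)C(C)(C)[C@@]12CCC(CCl)=CC2 | intermediate
17 | (4R,6R)-4-bromo-9-(chloromethyl)-5,5-dimethyl-1-methylidenespiro[5.5]undec-8-en-3-one | C=C1CC(=O)[C@H](Br)C(C)(C)[C@@]12CCC(CCl)=CC2 | intermediate
18 | (3S,4R,6R)-4-bromo-9-(chloromethyl)-5,5-dimethyl-1-methylidenespiro[5.5]undec-8-en-3-ol | C=C1C[C@H](O)[C@H](Br)C(C)(C)[C@@]12CCC(CCl)=CC2 | intermediate
19 | (3S,4R,6R)-4-bromo-9-(chloromethyl)-5,5-dimethyl-1-methylidene-3-(triethylsilyloxy)spiro[5.5]undec-8-ene | C=C1C[C@H](O[Si](CC)(CC)CC)[C@H](Br)C(C)(C)[C@@]12CCC(CCl)=CC2 | intermediate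
20 | (3S,4R,6R,8R,9S)-4-bromo-9-(chloromethyl)-5,5-dimethyl-1-methylidene-3-(triethylsilyloxy)spiro[5.5]undecane-8,9-diol | C=C1C[C@H](O[Si](CC)(CC)CC)[C@H](Br)C(C)(C)[C@@]12CC[C@@](O)(CCl)[C@H](O)C2 | intermediate
21 | (3S,4R,6R,9S)-4-bromo-9-(chloromethyl)-9-hydroxy-5,5-dimethyl-1-methylidene-3-(triethylsilyloxy)spiro[5.5]undecan-8-one | C=C1C[C@H](O[Si](CC)(CC)CC)[C@H](Br)C(C)(C)[C@@]12CC[C@@](O)(CCl)C(=O)C2 | intermediate
22 | (3S,4R,6R,9S)-4-bromo-9-(chloromethyl)-3,9-dihydroxy-5,5-dimethyl-1-methylidenespiro[5.5]undecan-8-one | C=C1C[C@H](O)[C@H](Br)C(C)(C)[C@@]12CC[C@@](O)(CCl)C(=O)C2 | target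

**Step count**

Total: 13 steps. Longest linear sequence: 11 steps (steps 1, 2 and 5–13 from dimedone; the diene branch, steps 3–4, joins at step 5 and is equally long).

**Steps most likely to fail, with fallbacks**

Step 5 (key Diels–Alder reaction).
- What may go wrong: the donor-substituted (vinylogous ester) exocyclic enone may be activated too weakly by the acid, so that oligomerisation of diene 9 or self-dimerisation of 6 outruns the cycloaddition. Regio- and enantiofacial control may also erode with the weakly donating chloromethyl diene.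
- Fallback, from 2 back to 10: enolate alkylation, decarboxylative asymmetric allylic alkylation and ring-closing metathesis; ring B remains the last ring closed.
- Commercially available 3-methylideneoxolan-2-one is opened with Me3SiI and esterified in the same flask with MeOH to methyl 4-iodo-2-methylidenebutanoate F1. This is reduced with iBu2AlH to 4-iodo-2-methylidenebutan-1-ol F2 and silylated (tBuMe2SiCl, imidazole) to tert-butyl[(4-iodo-2-methylidenebutyl)oxy]dimethylsilane F3.
- Kinetic α′-alkylation of 2 (LiN(iPr)2, then F3) gives the racemic alkylated vinylogous ester F4. O-Acylation of its lithium enolate with allyl chloroformate gives the allyl enol carbonate F5.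
- Pd2(dba)3 (zerovalent palladium) with a tert-butyl-PHOX-type ligand of the appropriate configuration effects decarboxylative asymmetric allylic alkylation to the α-quaternary allyl ketone F6.
- The second-generation Grubbs catalyst closes ring B to the spirocyclic silyl ether F7. Bu4NF liberates the spirocyclic allylic alcohol F8, and Appel chlorination (PPh3, CCl4) gives 10.

Step 8 (deconjugation).
- What may go wrong: the β,γ-unsaturated ketone may reconjugate during work-up, or the dienolate may lose bromide (Favorskii-type) before it is protonated.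
- Fallback, from 15 back to 18: reductive deconjugation through an enol ester. Compound 15 is converted under acid catalysis (isopropenyl acetate, TsOH, reflux) into the dienyl acetate F9. NaBH4 in EtOH/THF at 0 °C then cleaves the enol ester, the dienolate is protonated at the α-carbon by the solvent, and the β,γ-enone is reduced in the same flask. Alcohol 18 is thus reached without the free ketone 17 being handled; a C3 epimer, if formed, would be separated.

Step 11 (dihydroxylation of ring B).
- What may go wrong: competing osmylation of the exocyclic methylene of ring A.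
- Fallback, from 15 to 22: dihydroxylate while the only other alkene is a deactivated conjugated enone. OsO4/NMO on 15 gives the enone diol F10, protected (2,2-dimethoxypropane, PPTS) as the enone acetonide F11.
- The conditions of steps 8 and 9 are then applied: Me3SiOTf/Et3N gives the silyl dienol ether acetonide F12, Bu4NF/AcOH the β,γ-enone acetonide F13, and iBu2AlH the bromohydrin acetonide F14.
- Aqueous AcOH removes the acetonide to the triol F15. The vicinal diol is then oxidised chemoselectively in the presence of the isolated ring A alcohol with [(neocuproine)Pd(OAc)]2(OTf)2 and benzoquinone (MeCN/H2O), which gives 22 directly.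

**Further compounds**

F1 | step 5 | methyl 4-iodo-2-methylidenebutanoate | COC(=O)C(=C)CCI
F2 | step 5 | 4-iodo-2-methylidenebutan-1-ol | OCC(=C)CCI
F3 | step 5 | tert-butyl[(4-iodo-2-methylidenebutyl)oxy]dimethylsilane | CC(C)(C)[Si](C)(C)OCC(=C)CCI
F4 | step 5 | (6RS)-6-{4-[(tert-butyldimethylsilyl)oxy]-3-methylidenebutyl}-5,5-dimethyl-3-(2-methylpropoxy)cyclohex-2-en-1-one | CC(C)COC1=CC(=O)C(CCC(=C)CO[Si](C)(C)C(C)(C)C)C(C)(C)C1
F5 | step 5 | prop-2-en-1-yl 2-{4-[(tert-butyldimethylsilyl)oxy]-3-methylidenebutyl}-3,3-dimethyl-5-(2-methylpropoxy)cyclohexa-1,5-dien-1-yl carbonate | C=CCOC(=O)OC1=C(CCC(=C)CO[Si](C)(C)C(C)(C)C)C(C)(C)CC(OCC(C)C)=C1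
F6 | step 5 | (6S)-6-allyl-6-{4-[(tert-butyldimethylsilyl)oxy]-3-methylidenebutyl}-5,5-dimethyl-3-(2-methylpropoxy)cyclohex-2-en-1-one | O=C1C=C(OCC(C)C)CC(C)(C)[C@@]1(CC=C)CCC(=C)CO[Si](C)(C)C(C)(C)C
F7 | step 5 | (6S)-9-{[(tert-butyldimethylsilyl)oxy]methyl}-5,5-dimethyl-3-(2-methylpropoxy)spiro[5.5]undeca-2,8-dien-1-one | O=C1C=C(OCC(C)C)CC(C)(C)[C@@]12CCC(CO[Si](C)(C)C(C)(C)C)=CC2
F8 | step 5 | (6S)-9-(hydroxymethyl)-5,5-dimethyl-3-(2-methylpropoxy)spiro[5.5]undeca-2,8-dien-1-one | O=C1C=C(OCC(C)C)CC(C)(C)[C@@]12CCC(CO)=CC2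
F9 | step 8 | (4R,6R)-4-bromo-9-(chloromethyl)-5,5-dimethyl-1-methylidenespiro[5.5]undeca-2,8-dien-3-yl acetate | C=C1C=C(OC(C)=O)[C@H](Br)C(C)(C)[C@@]12CCC(CCl)=CC2
F10 | step 11 | (4R,6R,8R,9S)-4-bromo-9-(chloromethyl)-8,9-dihydroxy-1,5,5-trimethylspiro[5.5]undec-1-en-3-one | CC1=CC(=O)[C@H](Br)C(C)(C)[C@@]12CC[C@@](O)(CCl)[C@H](O)C2
F11 | step 11 | (4R,6R,8R,9S)-4-bromo-9-(chloromethyl)-8,9-(isopropylidenedioxy)-1,5,5-trimethylspiro[5.5]undec-1-en-3-one | CC1=CC(=O)[C@H](Br)C(C)(C)[C@@]12CC[C@]3(CCl)OC(C)(C)O[C@@H]3C2
F12 | step 11 | (4R,6R,8R,9S)-4-bromo-9-(chloromethyl)-8,9-(isopropylidenedioxy)-5,5-dimethyl-1-methylidene-3-(trimethylsilyloxy)spiro[5.5]undec-2-ene | C=C1C=C(O[Si](C)(C)C)[C@H](Br)C(C)(C)[C@@]12CC[C@]3(CCl)OC(C)(C)O[C@@H]3C2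
F13 | step 11 | (4R,6R,8R,9S)-4-bromo-9-(chloromethyl)-8,9-(isopropylidenedioxy)-5,5-dimethyl-1-methylidenespiro[5.5]undecan-3-one | C=C1CC(=O)[C@H](Br)C(C)(C)[C@@]12CC[C@]3(CCl)OC(C)(C)O[C@@H]3C2
F14 | step 11 | (3S,4R,6R,8R,9S)-4-bromo-9-(chloromethyl)-8,9-(isopropylidenedioxy)-5,5-dimethyl-1-methylidenespiro[5.5]undecan-3-ol | C=C1C[C@H](O)[C@H](Br)C(C)(C)[C@@]12CC[C@]3(CCl)OC(C)(C)O[C@@H]3C2
F15 | step 11 | (3S,4R,6R,8R,9S)-4-bromo-9-(chloromethyl)-5,5-dimethyl-1-methylidenespiro[5.5]undecane-3,8,9-triol | C=C1C[C@H](O)[C@H](Br)C(C)(C)[C@@]12CC[C@@](O)(CCl)[C@H](O)C2
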